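Ring B positions keep the numbering of the target (C1–C4, C4a, C8a) in every intermediate, including the cyclobutanone; pyranone atoms are primed (O1′, C2′=O, C4′ bonded to C1, C6′ bearing the carboxyl).

## Analysis of the target

Target 17 is a 1,2-dihydronaphthalene: ring A is a catechol (OH at C6 and C7), and ring B carries a carboxylic acid on sp3 C2 and a second one on C3 of the C3=C4 double bond, which is conjugated with ring A. At sp3 C1 sits a 2-oxo-2H-pyran-4-yl ring with a third acid at C6′. The only stereocentres are the adjacent C1 (R) and C2 (S), and their substituents are trans. C1–H is benzylic and, through C4′=C3′–C2′=O, vinylogously α to the lactone carbonyl, so C1 is labile to base and settles trans to the C2 substituent. C2–H is only α to a carboxyl, so C2 is the centre that has to carry the absolute configuration. The pyranone is an enol lactone and a double Michael acceptor that hydroxide, alkoxide and amines open; base also shifts the C3=C4 double bond toward C2=C3, after which air aromatises ring B, and the catechol oxidises easily. The synthesis is hard because three acids and a catechol must be unmasked without base, an electrophilic heterocycle must be carried through C–C bond formation, and C2 must be set in a skeleton with few handles. The route rests on one feature: C1 and C4 are bonded to the neighbouring ring A carbons C8a and C4a, ring A is symmetrically oxygenated, and C1 can be ionised because of the pyranone. Ring A can therefore be delivered as a symmetrical aryne that inserts into the C1–C4 bond of a four-carbon ring.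

## Retrosynthetic reasoning

**17 ⇒ 16 ⇒ 15.** Only O–C(alkyl) bonds are cut: two aryl methyl ethers, one tert-butyl ester at C2 and two methyl esters. The masks are needed because a free catechol and free acids would not survive the fluoride, Lewis acid and hydride steps. The C2 ester is tert-butyl because it is the most hindered ester and sits on the stereocentre, so it should leave by alkyl–oxygen cleavage under the same Lewis acid that cleaves the ethers. The forward steps must be acidic throughout, so that the pyranone, the C3=C4 position and C2 are untouched.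

**15 ⇒ 14 ⇒ 13.** The C3=C4 double bond is traced back to a C4 alcohol and then to a C4 ketone; no skeletal bond is cut. A C4 ketone is what an acyl-type bond to C4a leaves behind, and it is also the handle that makes C3 nucleophilic. The forward dehydration is helped by the C7 methoxy group para to C4a, and only C3 offers a β-hydrogen.

**13 ⇒ 11 (through 12).** The C3–carboxyl bond is cut. It is cut here and not earlier because an ester on C3 of the four-membered precursor would make C3 the most acidic site, and the aryne would then insert into C3–C4 instead of C1–C4. The forward reaction has to carboxylate the only enolisable α-carbon of the aryl ketone without a nucleophilic base, which points to magnesium-assisted soft enolisation and capture of a one-carbon electrophile as a chelate.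

**11 ⇒ 8 + 9 (through 10).** This is the key disconnection: C1–C8a and C4–C4a are cut together. Ring A leaves as the symmetrical aryne 10, made from 9, and ring B contracts to the cyclobutanone 8, in which C1 and C4 are directly bonded. Other cuts in ring B are worse: C1–C2 or C2–C3 would need acyclic control of two centres, and a Friedel–Crafts closure at C1 would need a cation next to the electron-poor pyranone. The gain is both ring B bonds in one step and a convergent union of the arene with a small chiral fragment that already carries the heterocycle. The C1 configuration comes for free, by equilibration. The forward reaction needs C1 to be the carbanion, which the pyranone ensures, and C2 to stay untouched.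

**8 ⇒ 7 + 5.** The C1–C4′ bond is cut between a ketone α-carbon and the 4-position of the pyranone. C4′ of a 4-bromopyranone is a vinylogous acyl bromide, and the α-carbon of the cyclobutanone is delivered as the enol silane 7. The new centre needs no control because it equilibrates, and the ester-bearing carbon keeps the configuration already present in 7.

**7 ⇒ 6.** No skeletal bond is cut. Compound 6 has a mirror plane through the carbonyl carbon and the ester-bearing carbon, and 7 results from removing a proton from one of the two enantiotopic methylene groups and fixing the choice as a silyl enol ether. A chiral lithium amide is used and not a chiral secondary-amine catalyst, because 4-bromopyranones consume amines by substitution at C4′. This is the only step that creates absolute configuration.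

**5 ⇒ 4 ⇒ 3 ⇒ 2 ⇒ 1.** These are functional group changes on a commercial pyranone: ester from acid, acid from aldehyde, aldehyde from the 6-methyl group, bromide from the 4-hydroxyl. The bromide is installed first so that the acidic 4-hydroxyl is absent during the oxidations, and the ester is made last under neutral conditions so that no alkoxide meets the C4′ bromide.

## Alternatives that were turned down

**Alternative 1:** The pyranone is disconnected at its lactone bond O1′–C2′ and traced to an aromatic ring. The precursor is the pendant catechol dimethyl (1R,2S)-1-(3,4-dihydroxyphenyl)-6,7-dimethoxy-1,2-dihydronaphthalene-2,3-dicarboxylate A1. In the forward step a non-heme extradiol dioxygenase (divalent iron) and O2 cut the C4″–C5″ bond next to the diol, the semialdehyde closes through its enol oxygen to a cyclic hemiacetal, and a dehydrogenase in the same pot oxidises it to the lactone. The product is 4-[(1R,2S)-6,7-dimethoxy-2,3-bis(methoxycarbonyl)-1,2-dihydronaphthalen-1-yl]-2-oxo-2H-pyran-6-carboxylic acid A2.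
- For: it follows the likely biogenesis, forms the heterocycle at the right oxidation level with C6′ already an acid, and runs in water near neutral pH. After A2 only deprotection remains. In step economy after the carbon skeleton and in mildness it is stronger than the chosen route.
- Against: it depends on an enzyme accepting a bulky, lipophilic, non-natural substrate and cutting C4″–C5″ and not C2″–C3″ or the bond between the hydroxyls. That cannot be argued from structure. Two proteins and a cofactor cycle must work together, and the open semialdehyde can condense with ammonia or amine buffers to a pyridine. A1 must still be made as one enantiomer, which oxidative phenol coupling does not give without an auxiliary or a resolution.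
- In its place the chosen route offers a key step whose selectivities follow from acidity, strain and symmetry, and a single reagent-controlled step that sets the configuration.

**Alternative 2:** The pyranone is cut into two alkynes: 3-[(1R,2S)-6,7-dimethoxy-2,3-bis(methoxycarbonyl)-1,2-dihydronaphthalen-1-yl]prop-2-ynoic acid A3 and 3,3-diethoxyprop-1-yne A4. In the forward step [(Ph3P)Au]OTf, from Ph3PAuCl and AgOTf, adds the acid across the terminal alkyne (O1′–C6′), and the enol ester closes 6-endo-dig on the gold-activated alkynoate (C4′–C5′). The product is dimethyl (1R,2S)-1-[6-(diethoxymethyl)-2-oxo-2H-pyran-4-yl]-6,7-dimethoxy-1,2-dihydronaphthalene-2,3-dicarboxylate A5.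
- For: it is catalytic, convergent and free of base. In catalyst economy, and in avoiding a stoichiometric silyl triflate, it is stronger than the chosen route.
- Against: C1 in A3 is benzylic and propargylic, so propargyl–allenyl isomerisation threatens the stereocentre. The C2 ester carbonyl can attack the activated alkyne in a five-membered mode. The acetal is exposed to a cationic gold and silver medium. C6′ arrives two oxidation levels low, so acetal cleavage and aldehyde oxidation beside an electron-rich styrene are added before deprotection. A3 itself needs a C1-alkynyl dihydronaphthalene as a single enantiomer.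
- The chosen route brings in the pyranone with C6′ already at the acid level and uses its electron demand as the activating element of the key step.

**Alternative 3:** Ring B is cut at C2–C3 and C4–C4a. The pieces are dimethyl 2-{(S)-(3,4-dimethoxyphenyl)[6-(methoxycarbonyl)-2-oxo-2H-pyran-4-yl]methyl}propanedioate A6 and methyl (E)-3-methoxyprop-2-enoate A7. In the forward step Mn(OAc)3 (trivalent manganese) with Cu(OAc)2 in acetic acid oxidises the malonate to its radical, which adds to the ester-bearing carbon of A7. The α-methoxy radical is oxidised to an oxocarbenium ion, which closes on ring A para to a methoxy group. The product is trimethyl (1R)-4,6,7-trimethoxy-1-[6-(methoxycarbonyl)-2-oxo-2H-pyran-4-yl]-3,4-dihydronaphthalene-2,2,3(1H)-tricarboxylate A8, as a mixture at C3 and C4.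
- For: the reagents are cheap, two ring bonds form at once, and the C3 carboxyl and a C4 leaving group arrive together. The chosen route needs three steps to install the C3 carboxyl and the alkene, so on that point this alternative is stronger.
- Against: the only stereocentre in A6 is the acidic, doubly activated C1, a poor store of absolute configuration and hard to make enantioselectively. C2 is set only later, when one malonate ester is removed, with no control element, and the hot halide conditions usual for that dealkoxycarbonylation would attack the pyranone. The tertiary C1–H and the pyranone diene are exposed to a one-electron oxidant in hot acetic acid.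
- The chosen route stores chirality at the non-acidic C2 and lets C1 follow by equilibration.

Key step: step 7

## Route

The enantiomer of lithium bis(1-phenylethyl)amide that gives the (R)-enol silane 7 is used in step 5.

Step 1
Reactants: 1 4-hydroxy-6-methyl-2H-pyran-2-one (triacetic acid lactone)
Product: 2 4-bromo-6-methyl-2H-pyran-2-one
Conditions: Bu4NBr, P2O5, toluene, 100 °C
Reagents that add atoms: tetrabutylammonium bromide, CCCC[N+](CCCC)(CCCC)CCCC.[Br-]
Why: The 4-hydroxyl is a vinylogous carboxylic acid; P2O5 phosphorylates it and bromide displaces the phosphate at C4 by addition–elimination (deoxybromination of a vinylogous acid), leaving the lactone and the 6-methyl group untouched.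

Step 2
Reactants: 2 4-bromo-6-methyl-2H-pyran-2-one
Product: 3 4-bromo-2-oxo-2H-pyran-6-carbaldehyde
Conditions: SeO2, 1,4-dioxane, 150 °C (sealed tube)
Reagents that add atoms: selenium dioxide, O=[Se]=O
Why: Riley oxidation: the 6-methyl group is allylic to C5=C6 and vinylogously α to the lactone, so SeO2 should take it to the aldehyde by ene reaction and [2,3]-shift, as with other 4-substituted 6-methylpyranones; no nucleophile is present that could displace the C4 bromide.

Step 3
Reactants: 3 4-bromo-2-oxo-2H-pyran-6-carbaldehyde
Product: 4 4-bromo-2-oxo-2H-pyran-6-carboxylic acid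
Conditions: NaClO2, NaH2PO4, 2-methylbut-2-ene, t-BuOH/H2O, 0 °C → rt
Reagents that add atoms: sodium chlorite, [Na+].[O-]Cl=O
Why: Pinnick oxidation of the aldehyde in a weakly acidic buffer; 2-methylbut-2-ene removes the hypochlorous acid, and chlorite attacks neither the lactone nor the C4 bromide.

Step 4
Reactants: 4 4-bromo-2-oxo-2H-pyran-6-carboxylic acid
Product: 5 methyl 4-bromo-2-oxo-2H-pyran-6-carboxylate
Conditions: TMSCHN2, MeOH/toluene, 0 °C
Reagents that add atoms: (trimethylsilyl)diazomethane, C[Si](C)(C)C=[N+]=[N-]
Why: Esterification of the acid by diazomethane formed in situ from TMSCHN2 and methanol; the neutral conditions avoid methoxide, which would substitute the C4 bromide.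

Step 5
Reactants: 6 tert-butyl 3-oxocyclobutane-1-carboxylate
Product: 7 tert-butyl (1R)-3-[(trimethylsilyl)oxy]cyclobut-2-ene-1-carboxylate
Conditions: C2-symmetric bis(1-phenylethyl)amine (one enantiomer, chosen by trial to give (R)-7), n-BuLi, THF, −78 °C; then 6, TMSCl (in situ quench), −100 °C
Reagents that add atoms: chlorotrimethylsilane, C[Si](C)(C)Cl
Why: Enantioselective deprotonation of a prochiral 3-substituted cyclobutanone by a chiral lithium amide with in situ silylation; the base distinguishes the enantiotopic α-methylene groups, and the position of the enol double bond records that choice, which makes the ester-bearing carbon (the future C2) a stereocentre.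

Step 6
Reactants: 7 tert-butyl (1R)-3-[(trimethylsilyl)oxy]cyclobut-2-ene-1-carboxylate; 5 methyl 4-bromo-2-oxo-2H-pyran-6-carboxylate
Product: 8 tert-butyl (1R,2R)-2-[6-(methoxycarbonyl)-2-oxo-2H-pyran-4-yl]-3-oxocyclobutane-1-carboxylate
Conditions: TiCl4, CH2Cl2, −78 °C; aq. NaHCO3; then Et3N (cat.), CH2Cl2, rt
Reagents that add atoms: none
Why: Mukaiyama–Michael addition of the enol silane to C4′ of the TiCl4-activated pyranone followed by loss of bromide (addition–elimination at a vinylogous acyl bromide); the bond forms only at the enol carbon of 7, so the ester-bearing centre is carried over, and the new acidic centre is set trans by approach anti to the tert-butyl ester and by amine-catalysed equilibration.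

Step 7
Reactants: 8 tert-butyl (1R,2R)-2-[6-(methoxycarbonyl)-2-oxo-2H-pyran-4-yl]-3-oxocyclobutane-1-carboxylate; 9 4,5-dimethoxy-2-(trimethylsilyl)phenyl trifluoromethanesulfonate
Product: 11 tert-butyl (1R,2R)-6,7-dimethoxy-1-[6-(methoxycarbonyl)-2-oxo-2H-pyran-4-yl]-4-oxo-1,2,3,4-tetrahydronaphthalene-2-carboxylate, via 4,5-dimethoxybenzyne 10 (not isolated)
Conditions: CsF (3 equiv), MeCN, 40 °C, 9 (1.3 equiv) added over 4 h
Reagents that add atoms: none
Why: Proposed new method: fluoride desilylates 9, loss of triflate gives aryne 10, and the basic fluoride medium removes the C1 proton of 8, which is acidified by the ketone and, through C4′=C3′–C2′=O, by the lactone. The carbanion adds through C1 to the symmetrical aryne, so there is no regiochemical question, and the aryl anion attacks the adjacent strained C4 ketone (4-exo-trig) to give a benzocyclobutenoxide fused to the cyclobutane. This alkoxide fragments at C1–C4 and expels the C1 anion, now stabilised by the pyranone and the new aryl group, so C1–C8a and C4–C4a are formed and the four-membered ring becomes the six-membered ring B by a net two-carbon ring expansion, not by a direct six-membered closure. The closest known reaction is the aryne acyl-alkylation of β-keto esters, including ring expansion of cyclic ones; the new element is a vinylogous lactone as the anion-stabilising group in place of a directly attached ester. C2 is not deprotonated and keeps its configuration; C1 is protonated last and reversibly, so it takes the thermodynamic trans arrangement to the C2 ester. The step needs reaction at C1 and not at C3, at oxygen or at C3′, which is secured because C1 is by far the most acidic site and the exocyclic terminus of the dienolate. It needs the aryl anion to attack the ketone and not the C2 ester, which is secured because the aryne approaches anti to the bulky tert-butyl ester and the aryl anion then sits trans to it. It needs carbanion addition to outrun [4+2] addition of the aryne to the electron-poor pyranone, which slow addition of 9 and the mild temperature favour.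

Step 8
Reactants: 11 tert-butyl (1R,2R)-6,7-dimethoxy-1-[6-(methoxycarbonyl)-2-oxo-2H-pyran-4-yl]-4-oxo-1,2,3,4-tetrahydronaphthalene-2-carboxylate
Product: 13 2-tert-butyl 3-methyl (1R,2S)-6,7-dimethoxy-1-[6-(methoxycarbonyl)-2-oxo-2H-pyran-4-yl]-4-oxo-1,2,3,4-tetrahydronaphthalene-2,3-dicarboxylate, via keto acid 12 (not isolated)
Conditions: MgCl2, NaI, Et3N, CO2 (1 atm), MeCN, rt; cold 1 M HCl; then TMSCHN2, MeOH/toluene, 0 °C
Reagents that add atoms: carbon dioxide, O=C=O; (trimethylsilyl)diazomethane, C[Si](C)(C)C=[N+]=[N-]
Why: Soft enolisation: MgCl2 and Et3N form the magnesium enolate at C3, the only enolisable α-position of the aryl ketone, and CO2 is captured as the chelated magnesium β-keto carboxylate, which drives the reversible carboxylation (the principle of methyl magnesium carbonate, here at room temperature and without methoxide); Et3N is too weak to ionise C1–H, and the labile keto acid is esterified at once.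

Step 9
Reactants: 13 2-tert-butyl 3-methyl (1R,2S)-6,7-dimethoxy-1-[6-(methoxycarbonyl)-2-oxo-2H-pyran-4-yl]-4-oxo-1,2,3,4-tetrahydronaphthalene-2,3-dicarboxylate
Product: 14 2-tert-butyl 3-methyl (1R,2S)-4-hydroxy-6,7-dimethoxy-1-[6-(methoxycarbonyl)-2-oxo-2H-pyran-4-yl]-1,2,3,4-tetrahydronaphthalene-2,3-dicarboxylate
Conditions: NaBH4, CeCl3·7H2O, MeOH/THF, −78 → −40 °C
Reagents that add atoms: none
Why: Luche reduction: NaBH4 with CeCl3 reduces the ketone by 1,2-addition at low temperature and should spare the pyranone, which could only react by conjugate hydride addition; the configurations at C3 and C4 do not matter because both carbons become sp2 in the next step.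

Step 10
Reactants: 14 2-tert-butyl 3-methyl (1R,2S)-4-hydroxy-6,7-dimethoxy-1-[6-(methoxycarbonyl)-2-oxo-2H-pyran-4-yl]-1,2,3,4-tetrahydronaphthalene-2,3-dicarboxylate
Product: 15 2-tert-butyl 3-methyl (1R,2S)-6,7-dimethoxy-1-[6-(methoxycarbonyl)-2-oxo-2H-pyran-4-yl]-1,2-dihydronaphthalene-2,3-dicarboxylate
Conditions: p-TsOH·H2O (10 mol%), toluene, 50 °C
Reagents that add atoms: none
Why: Acid-catalysed E1 dehydration: the benzylic C4 cation is stabilised by the C7 methoxy group para to C4a, and loss of the C3 proton gives the alkene conjugated with ring A and the C3 ester; only C3 has a β-hydrogen, and partial loss of the tert-butyl group would be harmless because the next step removes it.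

Step 11
Reactants: 15 2-tert-butyl 3-methyl (1R,2S)-6,7-dimethoxy-1-[6-(methoxycarbonyl)-2-oxo-2H-pyran-4-yl]-1,2-dihydronaphthalene-2,3-dicarboxylate
Product: 16 (1R,2S)-6,7-dihydroxy-3-(methoxycarbonyl)-1-[6-(methoxycarbonyl)-2-oxo-2H-pyran-4-yl]-1,2-dihydronaphthalene-2-carboxylic acid
Conditions: BBr3, CH2Cl2, −78 → 0 °C; then H2O
Reagents that add atoms: none
Why: BBr3 cleaves the two aryl methyl ethers (complexation, then SN2 attack of bromide on methyl) and the tert-butyl ester (ionisation of the tert-butyl group); these non-basic conditions should leave the pyranone, the alkene and both stereocentres alone, and any methyl ester cleaved here only anticipates step 12.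

Step 12
Reactants: 16 (1R,2S)-6,7-dihydroxy-3-(methoxycarbonyl)-1-[6-(methoxycarbonyl)-2-oxo-2H-pyran-4-yl]-1,2-dihydronaphthalene-2-carboxylic acid
Product: 17 (1R,2S)-1-(6-carboxy-2-oxo-2H-pyran-4-yl)-6,7-dihydroxy-1,2-dihydronaphthalene-2,3-dicarboxylic acid
Conditions: 3 M HCl, 1,4-dioxane, 70 °C, argon
Reagents that add atoms: water, O
Why: Acid-catalysed acyl–oxygen hydrolysis of the two conjugated methyl esters; acid is used because hydroxide would open the pyranone and could move the C3=C4 double bond or epimerise C2, whereas under acid C1 and C2 are not ionised.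

## Compound list

1 | 4-hydroxy-6-methyl-2H-pyran-2-one (triacetic acid lactone) | Cc1cc(O)cc(=O)o1 | starting material
2 | 4-bromo-6-methyl-2H-pyran-2-one | Cc1cc(Br)cc(=O)o1 | intermediate
3 | 4-bromo-2-oxo-2H-pyran-6-carbaldehyde | O=Cc1cc(Br)cc(=O)o1 | intermediate
4 | 4-bromo-2-oxo-2H-pyran-6-carboxylic acid | OC(=O)c1cc(Br)cc(=O)o1 | intermediate
5 | methyl 4-bromo-2-oxo-2H-pyran-6-carboxylate | COC(=O)c1cc(Br)cc(=O)o1 | intermediate
6 | tert-butyl 3-oxocyclobutane-1-carboxylate | CC(C)(C)OC(=O)C1CC(=O)C1 | starting material
7 | tert-butyl (1R)-3-[(trimethylsilyl)oxy]cyclobut-2-ene-1-carboxylate | CC(C)(C)OC(=O)[C@@H]1CC(O[Si](C)(C)C)=C1 | intermediate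
8 | tert-butyl (1R,2R)-2-[6-(methoxycarbonyl)-2-oxo-2H-pyran-4-yl]-3-oxocyclobutane-1-carboxylate (trans) | O=C1C[C@@H](C(=O)OC(C)(C)C)[C@@H]1c1cc(C(=O)OC)oc(=O)c1 | intermediate
9 | 4,5-dimethoxy-2-(trimethylsilyl)phenyl trifluoromethanesulfonate | COc1cc(OS(=O)(=O)C(F)(F)F)c([Si](C)(C)C)cc1OC | starting material
10 | 4,5-dimethoxybenzyne (1,2-didehydro-4,5-dimethoxybenzene; not isolated) | COC1=CC#CC=C1OC | intermediate
11 | tert-butyl (1R,2R)-6,7-dimethoxy-1-[6-(methoxycarbonyl)-2-oxo-2H-pyran-4-yl]-4-oxo-1,2,3,4-tetrahydronaphthalene-2-carboxylate (1,2-trans) | O=C1c2cc(OC)c(OC)cc2[C@@H](c2cc(C(=O)OC)oc(=O)c2)[C@H](C(=O)OC(C)(C)C)C1 | intermediate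
12 | (1R,2S)-2-(tert-butoxycarbonyl)-6,7-dimethoxy-1-[6-(methoxycarbonyl)-2-oxo-2H-pyran-4-yl]-4-oxo-1,2,3,4-tetrahydronaphthalene-3-carboxylic acid (target numbering; C3 epimers; not isolated) | O=C1c2cc(OC)c(OC)cc2[C@@H](c2cc(C(=O)OC)oc(=O)c2)[C@H](C(=O)OC(C)(C)C)C1C(=O)O | intermediate
13 | 2-tert-butyl 3-methyl (1R,2S)-6,7-dimethoxy-1-[6-(methoxycarbonyl)-2-oxo-2H-pyran-4-yl]-4-oxo-1,2,3,4-tetrahydronaphthalene-2,3-dicarboxylate (C3 epimers, in equilibrium with the enol) | O=C1c2cc(OC)c(OC)cc2[C@@H](c2cc(C(=O)OC)oc(=O)c2)[C@H](C(=O)OC(C)(C)C)C1C(=O)OC | intermediate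
14 | 2-tert-butyl 3-methyl (1R,2S)-4-hydroxy-6,7-dimethoxy-1-[6-(methoxycarbonyl)-2-oxo-2H-pyran-4-yl]-1,2,3,4-tetrahydronaphthalene-2,3-dicarboxylate (mixture at C3 and C4) | OC1c2cc(OC)c(OC)cc2[C@@H](c2cc(C(=O)OC)oc(=O)c2)[C@H](C(=O)OC(C)(C)C)C1C(=O)OC | intermediate
15 | 2-tert-butyl 3-methyl (1R,2S)-6,7-dimethoxy-1-[6-(methoxycarbonyl)-2-oxo-2H-pyran-4-yl]-1,2-dihydronaphthalene-2,3-dicarboxylate | COC(=O)C1=Cc2cc(OC)c(OC)cc2[C@@H](c2cc(C(=O)OC)oc(=O)c2)[C@@H]1C(=O)OC(C)(C)C | intermediate
16 | (1R,2S)-6,7-dihydroxy-3-(methoxycarbonyl)-1-[6-(methoxycarbonyl)-2-oxo-2H-pyran-4-yl]-1,2-dihydronaphthalene-2-carboxylic acid | COC(=O)C1=Cc2cc(O)c(O)cc2[C@@H](c2cc(C(=O)OC)oc(=O)c2)[C@@H]1C(=O)O | intermediate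
17 | (1R,2S)-1-(6-carboxy-2-oxo-2H-pyran-4-yl)-6,7-dihydroxy-1,2-dihydronaphthalene-2,3-dicarboxylic acid | O=C(O)C1=Cc2cc(O)c(O)cc2[C@@H](c2cc(C(=O)O)oc(=O)c2)[C@@H]1C(=O)O | target

## Step count and least certain steps

Total: 12 steps. Longest linear sequence: 11 steps (1 → 17 through steps 1–4 and 6–12); the cyclobutanone branch (6 → 17, steps 5–12) has 8 steps.

**Step 7 (key step).**
- What may go wrong: protonation of the aryl anion before it reaches the ketone, which stops the sequence at simple arylation of C1.
- [4+2] cycloaddition of the aryne across the pyranone diene with loss of CO2.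
- Retro-Claisen opening of the strained, activated cyclobutanone by adventitious water under fluoride.
- Capture of the aryl anion by the C2 ester if the aryne approaches syn to it.
- Fallback (known reactions, the same two bonds formed one after the other): it sets out from 8. Monovalent rhodium ([Rh(OH)(cod)]2, P(t-Bu)3, dioxane, 80 °C) adds commercial (2-bromo-4,5-dimethoxyphenyl)boronic acid to the cyclobutanone carbonyl. The rhodium cyclobutanolate opens by β-carbon elimination toward the pyranone-stabilised carbon, which forms C4–C4a and gives, after protonation, tert-butyl (2S)-4-(2-bromo-4,5-dimethoxyphenyl)-2-{[6-(methoxycarbonyl)-2-oxo-2H-pyran-4-yl]methyl}-4-oxobutanoate F1. Intramolecular arylation of the pyranone-activated methylene by the aryl bromide with zerovalent palladium (Pd(OAc)2, P(t-Bu)3·HBF4, Cs2CO3, toluene, 80 °C) then forms C1–C8a, and the base equilibrates C1 to trans. The fallback comes back to the route at 11.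

**Step 6.**
- What may go wrong: attack of the enol silane at C6′ instead of C4′ of the activated pyranone, or cleavage of the tert-butyl ester by TiCl4 before the coupling is complete. The C4′ preference is inferred from how 4-halopyranones behave toward other nucleophiles.
- Fallback (anionic instead of Lewis-acid coupling): it sets out from 6. The chiral lithium amide (the enantiomer that delivers F2), made from the amine hydrochloride and two equivalents of n-BuLi so that LiCl is present, converts 6 at −78 °C into lithium (3R)-3-(tert-butoxycarbonyl)cyclobut-1-en-1-olate F2. Bromide 5 (0.45 equiv) is added at −78 °C; half of the enolate serves as base for the acidic product. Addition–elimination at C4′, acidic quench and equilibration return the route to 8.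

**Step 5.**
- What may go wrong: weak discrimination between the enantiotopic methylene groups, because the ester is a small, polar substituent, and erosion of the enol silane on handling.
- Fallback (resolution instead of asymmetric deprotonation): it sets out from 6. LiHMDS and TMSCl give racemic 7, an equal mixture of 7 and tert-butyl (1S)-3-[(trimethylsilyl)oxy]cyclobut-2-ene-1-carboxylate F3. Step 6 on this mixture gives racemic trans product, which preparative chromatography on a chiral stationary phase separates into 8 and tert-butyl (1S,2S)-2-[6-(methoxycarbonyl)-2-oxo-2H-pyran-4-yl]-3-oxocyclobutane-1-carboxylate F4. The route is rejoined at 8.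

**Step 8.**
- What may go wrong: incomplete carboxylation because the chelate forms slowly next to the bulky C2 ester, and decarboxylation of the keto acid during acidification before it is esterified.
- Fallback (the C3 carbon enters as a formyl group, and steps 9 and 10 are no longer needed): it sets out from 11. Vilsmeier–Haack–Arnold reaction (POCl3, DMF, 0 → 50 °C) gives tert-butyl (1R,2S)-4-chloro-3-formyl-6,7-dimethoxy-1-[6-(methoxycarbonyl)-2-oxo-2H-pyran-4-yl]-1,2-dihydronaphthalene-2-carboxylate F5. Pinnick oxidation gives (1R,2S)-2-(tert-butoxycarbonyl)-4-chloro-6,7-dimethoxy-1-[6-(methoxycarbonyl)-2-oxo-2H-pyran-4-yl]-1,2-dihydronaphthalene-3-carboxylic acid F6. TMSCHN2 gives 2-tert-butyl 3-methyl (1R,2S)-4-chloro-6,7-dimethoxy-1-[6-(methoxycarbonyl)-2-oxo-2H-pyran-4-yl]-1,2-dihydronaphthalene-2,3-dicarboxylate F7. Hydrodechlorination of the β-chloro enoate with zerovalent palladium and formate (Pd(OAc)2, PCy3, HCO2H, Et3N, DMF, 80 °C) comes back to the route at 15.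

**Step 2.**
- What may go wrong: decomposition or over-oxidation at 150 °C, and hydrolytic loss of the C4 bromide by the water that the oxidation forms.
- Fallback (halogenation and oxygen transfer instead of direct oxidation): it sets out from 2. Wohl–Ziegler bromination (NBS, AIBN, PhCF3, 80 °C) gives 4-bromo-6-(bromomethyl)-2H-pyran-2-one F8. Kornblum oxidation (AgBF4, DMSO, rt; then Et3N) comes back to the route at 3.

**Step 12.**
- What may go wrong: slow hydrolysis of the conjugated esters, and during long heating migration of the C3=C4 double bond toward C2=C3, which would lose C2, and air oxidation of ring B or the catechol.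
- Fallback (cleavage at the methyl carbon instead of the acyl carbon): it sets out from 16. Anhydrous LiI in ethyl acetate at reflux removes both methyl groups by SN2 attack of iodide, and acidification comes back at 17; no new compound arises (F0).

## Further compounds

F1 | step 7 | tert-butyl (2S)-4-(2-bromo-4,5-dimethoxyphenyl)-2-{[6-(methoxycarbonyl)-2-oxo-2H-pyran-4-yl]methyl}-4-oxobutanoate | COc1cc(Br)c(cc1OC)C(=O)C[C@@H](C(=O)OC(C)(C)C)Cc1cc(C(=O)OC)oc(=O)c1
F2 | step 6 | lithium (3R)-3-(tert-butoxycarbonyl)cyclobut-1-en-1-olate | [Li+].[O-]C1=C[C@H](C(=O)OC(C)(C)C)C1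
F3 | step 5 | tert-butyl (1S)-3-[(trimethylsilyl)oxy]cyclobut-2-ene-1-carboxylate | CC(C)(C)OC(=O)[C@H]1CC(O[Si](C)(C)C)=C1
F4 | step 5 | tert-butyl (1S,2S)-2-[6-(methoxycarbonyl)-2-oxo-2H-pyran-4-yl]-3-oxocyclobutane-1-carboxylate | O=C1C[C@H](C(=O)OC(C)(C)C)[C@H]1c1cc(C(=O)OC)oc(=O)c1
F5 | step 8 | tert-butyl (1R,2S)-4-chloro-3-formyl-6,7-dimethoxy-1-[6-(methoxycarbonyl)-2-oxo-2H-pyran-4-yl]-1,2-dihydronaphthalene-2-carboxylate | O=CC1=C(Cl)c2cc(OC)c(OC)cc2[C@@H](c2cc(C(=O)OC)oc(=O)c2)[C@@H]1C(=O)OC(C)(C)C
F6 | step 8 | (1R,2S)-2-(tert-butoxycarbonyl)-4-chloro-6,7-dimethoxy-1-[6-(methoxycarbonyl)-2-oxo-2H-pyran-4-yl]-1,2-dihydronaphthalene-3-carboxylic acid | OC(=O)C1=C(Cl)c2cc(OC)c(OC)cc2[C@@H](c2cc(C(=O)OC)oc(=O)c2)[C@@H]1C(=O)OC(C)(C)C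
F7 | step 8 | 2-tert-butyl 3-methyl (1R,2S)-4-chloro-6,7-dimethoxy-1-[6-(methoxycarbonyl)-2-oxo-2H-pyran-4-yl]-1,2-dihydronaphthalene-2,3-dicarboxylate | COC(=O)C1=C(Cl)c2cc(OC)c(OC)cc2[C@@H](c2cc(C(=O)OC)oc(=O)c2)[C@@H]1C(=O)OC(C)(C)C
F8 | step 2 | 4-bromo-6-(bromomethyl)-2H-pyran-2-one | BrCc1cc(Br)cc(=O)o1
F0 | step 12 | none | none
A1 | alternative 1 | dimethyl (1R,2S)-1-(3,4-dihydroxyphenyl)-6,7-dimethoxy-1,2-dihydronaphthalene-2,3-dicarboxylate | COC(=O)C1=Cc2cc(OC)c(OC)cc2[C@@H](c2ccc(O)c(O)c2)[C@@H]1C(=O)OC
A2 | alternative 1 | 4-[(1R,2S)-6,7-dimethoxy-2,3-bis(methoxycarbonyl)-1,2-dihydronaphthalen-1-yl]-2-oxo-2H-pyran-6-carboxylic acid | COC(=O)C1=Cc2cc(OC)c(OC)cc2[C@@H](c2cc(C(=O)O)oc(=O)c2)[C@@H]1C(=O)OC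
A3 | alternative 2 | 3-[(1R,2S)-6,7-dimethoxy-2,3-bis(methoxycarbonyl)-1,2-dihydronaphthalen-1-yl]prop-2-ynoic acid | COC(=O)C1=Cc2cc(OC)c(OC)cc2[C@@H](C#CC(=O)O)[C@@H]1C(=O)OC
A4 | alternative 2 | 3,3-diethoxyprop-1-yne | C#CC(OCC)OCC
A5 | alternative 2 | dimethyl (1R,2S)-1-[6-(diethoxymethyl)-2-oxo-2H-pyran-4-yl]-6,7-dimethoxy-1,2-dihydronaphthalene-2,3-dicarboxylate | COC(=O)C1=Cc2cc(OC)c(OC)cc2[C@@H](c2cc(C(OCC)OCC)oc(=O)c2)[C@@H]1C(=O)OC
A6 | alternative 3 | dimethyl 2-{(S)-(3,4-dimethoxyphenyl)[6-(methoxycarbonyl)-2-oxo-2H-pyran-4-yl]methyl}propanedioate | COC(=O)C(C(=O)OC)[C@@H](c1ccc(OC)c(OC)c1)c1cc(C(=O)OC)oc(=O)c1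
A7 | alternative 3 | methyl (E)-3-methoxyprop-2-enoate | CO/C=C/C(=O)OC
A8 | alternative 3 | trimethyl (1R)-4,6,7-trimethoxy-1-[6-(methoxycarbonyl)-2-oxo-2H-pyran-4-yl]-3,4-dihydronaphthalene-2,2,3(1H)-tricarboxylate (mixture at C3 and C4) | COC(=O)C1C(OC)c2cc(OC)c(OC)cc2[C@@H](c2cc(C(=O)OC)oc(=O)c2)C1(C(=O)OC)C(=O)OC
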